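## Retrosynthetic overview

1. Aristophenone A (25) ⇐ bis-allyl ether 23 by deallylation; the C7 prenyl of 23 ⇐ exo-face radical prenyl transfer to the C7 radical from xanthate 19 ⇐ alcohol 17 ⇐ C7 ketone 16.
2. Key disconnection: ring B of 16 is cut at C5–C6 and C1–C8, giving diprenyl acylphloroglucinol 10 and 1,3-dibromo-3-methylbutan-2-one 13. The dibromoketone is an oxyallyl-dication (double enolonium) C3 unit: each new bond joins a nucleophilic ring carbon to a ketone α-carbon.
3. 10 ⇐ Hoesch acylation of phloroglucinol with nitrile 4, then double C-prenylation.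
4. Ring order: the phloroglucinol ring is there from the start and becomes ring A on dearomatisation; ring B closes in the (3+3) key step; the C7 side chain and the catechol are finished last.

Assumption: PPAP numbering is used (C1 and C5 bridgeheads, C9 bridging ketone, C7 the ring-B CH, C8 the CMe2 carbon), CIP descriptors refer to the enol tautomer drawn, and the route is written for the pseudo-enantiomer of the cinchona catalyst that gives the (1S,5S) series.

## Route

Step 1
Reactants: 1 3,4-dihydroxybenzonitrile; 2 allyl bromide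
Product: 4 3,4-bis(allyloxy)benzonitrile, via 4-(allyloxy)-3-hydroxybenzonitrile 3 (not isolated)
Conditions: 2 (2.5 equiv), K2CO3 (3 equiv), DMF, 60 °C
Reagents that add atoms: allyl bromide (second equivalent of 2), C=CCBr
Why: double Williamson etherification (SN2 on allyl bromide), the more acidic 4-OH reacting first and the 3-OH with the second equivalent; no stereocentre is formed, and the allyl ethers tolerate the later base, hydride and radical steps.

Step 2
Reactants: 4 3,4-bis(allyloxy)benzonitrile; 5 phloroglucinol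
Product: 7 [3,4-bis(allyloxy)phenyl](2,4,6-trihydroxyphenyl)methanone, via ketiminium chloride 6 (not isolated)
Conditions: HCl (g), ZnCl2, Et2O, 0 °C; then H2O, 100 °C
Reagents that add atoms: water, O
Why: Hoesch acylation: the activated nitrile attacks the electron-rich phloroglucinol once, the ketiminium salt precipitates and is deactivated, and hydrolysis gives the aryl ketone; no stereocentre.

Step 3
Reactants: 7 [3,4-bis(allyloxy)phenyl](2,4,6-trihydroxyphenyl)methanone; 8 prenyl bromide (1-bromo-3-methylbut-2-ene)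
Product: 10 [3,4-bis(allyloxy)phenyl][2,4,6-trihydroxy-3,5-bis(3-methylbut-2-en-1-yl)phenyl]methanone, via monoprenyl ketone 9 (not isolated)
Conditions: 8 (2.1 equiv), 10% aq. KOH, 0 °C
Reagents that add atoms: prenyl bromide (second equivalent of 8), CC(C)=CCBr
Why: twofold C-alkylation of the acylphloroglucinol polyanion in water (soft allylic electrophile, protic medium favours C over O), one prenyl bromide at each of the two free ring carbons; no stereocentre, modest yield expected.

Step 4
Reactants: 11 3-methylbutan-2-one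
Product: 13 1,3-dibromo-3-methylbutan-2-one, via 3-bromo-3-methylbutan-2-one 12 (not isolated)
Conditions: Br2 (2.0 equiv), cat. 48% HBr, CH2Cl2, 0 °C to rt
Reagents that add atoms: bromine (first bromination), BrBr; bromine (second bromination), BrBr
Why: acid-catalysed ketone α-bromination, first through the more substituted enol at the tertiary carbon and then at the methyl group; no stereocentre.

Step 5 (key step)
Reactants: 10 [3,4-bis(allyloxy)phenyl][2,4,6-trihydroxy-3,5-bis(3-methylbut-2-en-1-yl)phenyl]methanone; 13 1,3-dibromo-3-methylbutan-2-one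
Product: 16 (1S,5S)-3-[3,4-bis(allyloxy)benzoyl]-4-hydroxy-8,8-dimethyl-1,5-bis(3-methylbut-2-en-1-yl)bicyclo[3.3.1]non-3-ene-2,7,9-trione, via bromoketone dienone 14 (not isolated), via oxyallyl zwitterion 15 (not isolated)
Conditions: O-allyl-N-(9-anthracenylmethyl)cinchonidinium or -cinchoninium bromide (20 mol %; the pseudo-enantiomer that delivers the (1S,5S) product), CsOH·H2O, 4 Å MS, CH2Cl2, −50 °C, slow addition of 13; then (CF3)2CHOH co-solvent, −50 °C to rt
Reagents that add atoms: none
Why: Proposed new method: an enantioselective alkylative dearomatisation followed by an interrupted-Favorskii (oxyallyl) ring closure, in which the chiral ammonium phenoxide ion pair of 10 C-alkylates one of its two homotopic prenylated ring carbons with the CH2Br of 13 (SN2 at an α-halo ketone, the ketone α-carbon acting as an enolonium) and so sets C5; in the fluorinated alcohol the new ketone enolises towards C6, loses the tertiary bromide to give oxyallyl cation 15, and C1 of the triketone enolate captures its tertiary terminus C8, which the three-atom tether allows only on the face carrying C6, so C1 follows from C5 (O-capture gives a tertiary α-keto enol ether that can re-ionise, C-capture is irreversible); the closest known chemistry is cinchona phase-transfer alkylative dearomatisation–annulation of diprenyl acylphloroglucinols with bis-electrophilic enals, and substitution of tertiary α-halo ketones by carbon nucleophiles through oxyallyl cations in fluorinated alcohols.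

Step 6
Reactants: 16 (1S,5S)-3-[3,4-bis(allyloxy)benzoyl]-4-hydroxy-8,8-dimethyl-1,5-bis(3-methylbut-2-en-1-yl)bicyclo[3.3.1]non-3-ene-2,7,9-trione
Product: 17 (1S,5S,7S)-3-[3,4-bis(allyloxy)benzoyl]-4,7-dihydroxy-8,8-dimethyl-1,5-bis(3-methylbut-2-en-1-yl)bicyclo[3.3.1]non-3-ene-2,9-dione (7-endo alcohol)
Conditions: NaBH4, THF–MeOH, −40 °C
Reagents that add atoms: none
Why: chemoselective 1,2-reduction of the only unhindered, non-enolised ketone (the β-triketone sits as its enolate, C9 is flanked by two quaternary carbons); hydride enters from the exo face to give the endo (axial) alcohol, a stereocentre that is erased in step 9.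

Step 7
Reactants: 17 (1S,5S,7S)-3-[3,4-bis(allyloxy)benzoyl]-4,7-dihydroxy-8,8-dimethyl-1,5-bis(3-methylbut-2-en-1-yl)bicyclo[3.3.1]non-3-ene-2,9-dione
Product: 19 O-[(1S,5S,7S)-3-[3,4-bis(allyloxy)benzoyl]-4-hydroxy-8,8-dimethyl-1,5-bis(3-methylbut-2-en-1-yl)-2,9-dioxobicyclo[3.3.1]non-3-en-7-yl] S-methyl carbonodithioate, via dipotassium xanthate salt 18 (not isolated)
Conditions: KN(SiMe3)2 (2.2 equiv), THF, −78 °C; CS2, −78 to 0 °C; MeI (1.05 equiv), 0 °C; aq. NH4Cl
Reagents that add atoms: carbon disulfide, S=C=S; iodomethane, CI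
Why: xanthate formation (first half of a Barton–McCombie sequence): the small electrophile CS2 reaches the hindered alkoxide, and the soft xanthate sulfur is methylated in preference to the delocalised triketone enolate; C7 configuration unchanged.

Step 8
Reactants: 20 allyl phenyl sulfone
Product: 22 (2-methylbut-3-en-2-yl)sulfonylbenzene, via (but-3-en-2-ylsulfonyl)benzene 21 (not isolated)
Conditions: n-BuLi, THF, −78 °C, then MeI; second portion of n-BuLi then MeI in the same flask
Reagents that add atoms: iodomethane (first methylation), CI; iodomethane (second methylation), CI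
Why: two rounds of α-deprotonation and α-selective methylation of an allylic sulfone anion; the product is achiral.

Step 9
Reactants: 19 O-alkyl S-methyl xanthate of the 7-endo alcohol; 22 (2-methylbut-3-en-2-yl)sulfonylbenzene
Product: 23 (1S,5S,7R)-3-[3,4-bis(allyloxy)benzoyl]-4-hydroxy-8,8-dimethyl-1,5,7-tris(3-methylbut-2-en-1-yl)bicyclo[3.3.1]non-3-ene-2,9-dione
Conditions: (Bu3Sn)2 (1.5 equiv), 22 (5 equiv), azobisisobutyronitrile, PhH, 80 °C, sunlamp
Reagents that add atoms: none
Why: Keck-type radical allyl transfer after Barton–McCombie fragmentation: Bu3Sn• adds to the thiocarbonyl, C7–O scission gives the secondary C7 radical, which adds to the CH2 terminus of 22 and expels PhSO2• to unveil the prenyl group; the radical is attacked on the exo face (the endo face is blocked by the C2–C4 bridge), so the new C–C bond is equatorial with H endo, which is the (7R) configuration of the target.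

Step 10
Reactants: 23 (1S,5S,7R)-3-[3,4-bis(allyloxy)benzoyl]-4-hydroxy-8,8-dimethyl-1,5,7-tris(3-methylbut-2-en-1-yl)bicyclo[3.3.1]non-3-ene-2,9-dione
Product: 25 Aristophenone A, via mono-allyl ether 24 (not isolated)
Conditions: Pd(PPh3)4 (5 mol %), morpholine (10 equiv), THF, rt; pH 4 buffer work-up
Reagents that add atoms: none
Why: Tsuji–Trost-type deallylation: zerovalent palladium ionises only the aryl allyl ethers (the C-prenyl groups cannot ionise) and excess morpholine traps the allyl fragment, so any transient O-allylation of the triketone is funnelled back; stereocentres untouched.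

## Compound list

1 | 3,4-dihydroxybenzonitrile | N#Cc1ccc(O)c(O)c1 | starting material
2 | allyl bromide (3-bromoprop-1-ene) | C=CCBr | starting material
3 | 4-(allyloxy)-3-hydroxybenzonitrile | N#Cc1ccc(OCC=C)c(O)c1 | intermediate (not isolated)
4 | 3,4-bis(allyloxy)benzonitrile | N#Cc1ccc(OCC=C)c(OCC=C)c1 | intermediate
5 | phloroglucinol (benzene-1,3,5-triol) | Oc1cc(O)cc(O)c1 | starting material
6 | [3,4-bis(allyloxy)phenyl](2,4,6-trihydroxyphenyl)methaniminium chloride | [NH2+]=C(c1ccc(OCC=C)c(OCC=C)c1)c1c(O)cc(O)cc1O.[Cl-] | intermediate (not isolated)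
7 | [3,4-bis(allyloxy)phenyl](2,4,6-trihydroxyphenyl)methanone | O=C(c1ccc(OCC=C)c(OCC=C)c1)c1c(O)cc(O)cc1O | intermediate
8 | prenyl bromide (1-bromo-3-methylbut-2-ene) | CC(C)=CCBr | starting material
9 | [3,4-bis(allyloxy)phenyl][2,4,6-trihydroxy-3-(3-methylbut-2-en-1-yl)phenyl]methanone | O=C(c1ccc(OCC=C)c(OCC=C)c1)c1c(O)cc(O)c(CC=C(C)C)c1O | intermediate (not isolated)
10 | [3,4-bis(allyloxy)phenyl][2,4,6-trihydroxy-3,5-bis(3-methylbut-2-en-1-yl)phenyl]methanone | O=C(c1ccc(OCC=C)c(OCC=C)c1)c1c(O)c(CC=C(C)C)c(O)c(CC=C(C)C)c1O | intermediate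
11 | 3-methylbutan-2-one | CC(=O)C(C)C | starting material
12 | 3-bromo-3-methylbutan-2-one | CC(=O)C(C)(C)Br | intermediate (not isolated)
13 | 1,3-dibromo-3-methylbutan-2-one | BrCC(=O)C(C)(C)Br | intermediate
14 | 4-[3,4-bis(allyloxy)benzoyl]-6-(3-bromo-3-methyl-2-oxobutyl)-3,5-dihydroxy-2,6-bis(3-methylbut-2-en-1-yl)cyclohexa-2,4-dien-1-one, quaternary carbon configured as C5 of 25 | O=C1C(CC=C(C)C)=C(O)C(C(=O)c2ccc(OCC=C)c(OCC=C)c2)=C(O)[C@]1(CC=C(C)C)CC(=O)C(C)(C)Br | intermediate (not isolated)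
15 | oxyallyl zwitterion formed from 14 by loss of HBr (side chain CH=C(O−)–C+Me2 on the same quaternary carbon) | O=C1C(CC=C(C)C)=C(O)C(C(=O)c2ccc(OCC=C)c(OCC=C)c2)=C(O)[C@]1(CC=C(C)C)C=C([O-])[C+](C)C | intermediate (not isolated)
16 | (1S,5S)-3-[3,4-bis(allyloxy)benzoyl]-4-hydroxy-8,8-dimethyl-1,5-bis(3-methylbut-2-en-1-yl)bicyclo[3.3.1]non-3-ene-2,7,9-trione | O=C1C[C@]2(CC=C(C)C)C(=O)[C@@](CC=C(C)C)(C(=O)C(C(=O)c3ccc(OCC=C)c(OCC=C)c3)=C2O)C1(C)C | intermediate
17 | (1S,5S,7S)-3-[3,4-bis(allyloxy)benzoyl]-4,7-dihydroxy-8,8-dimethyl-1,5-bis(3-methylbut-2-en-1-yl)bicyclo[3.3.1]non-3-ene-2,9-dione (7-OH endo) | O[C@H]1C[C@]2(CC=C(C)C)C(=O)[C@@](CC=C(C)C)(C(=O)C(C(=O)c3ccc(OCC=C)c(OCC=C)c3)=C2O)C1(C)C | intermediate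
18 | dipotassium salt of the 7-O-dithiocarbonate and triketone enolate of 17 | [K+].[K+].[S-]C(=S)O[C@H]1C[C@]2(CC=C(C)C)C(=O)[C@@](CC=C(C)C)(C(=O)C(C(=O)c3ccc(OCC=C)c(OCC=C)c3)=C2[O-])C1(C)C | intermediate (not isolated)
19 | O-[(1S,5S,7S)-3-[3,4-bis(allyloxy)benzoyl]-4-hydroxy-8,8-dimethyl-1,5-bis(3-methylbut-2-en-1-yl)-2,9-dioxobicyclo[3.3.1]non-3-en-7-yl] S-methyl carbonodithioate | CSC(=S)O[C@H]1C[C@]2(CC=C(C)C)C(=O)[C@@](CC=C(C)C)(C(=O)C(C(=O)c3ccc(OCC=C)c(OCC=C)c3)=C2O)C1(C)C | intermediate
20 | allyl phenyl sulfone | C=CCS(=O)(=O)c1ccccc1 | starting material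
21 | (but-3-en-2-ylsulfonyl)benzene (racemic) | C=CC(C)S(=O)(=O)c1ccccc1 | intermediate (not isolated)
22 | (2-methylbut-3-en-2-yl)sulfonylbenzene | C=CC(C)(C)S(=O)(=O)c1ccccc1 | intermediate
23 | (1S,5S,7R)-3-[3,4-bis(allyloxy)benzoyl]-4-hydroxy-8,8-dimethyl-1,5,7-tris(3-methylbut-2-en-1-yl)bicyclo[3.3.1]non-3-ene-2,9-dione (7-prenyl exo) | CC(C)=CC[C@@H]1C[C@]2(CC=C(C)C)C(=O)[C@@](CC=C(C)C)(C(=O)C(C(=O)c3ccc(OCC=C)c(OCC=C)c3)=C2O)C1(C)C | intermediate
24 | (1S,5S,7R)-3-[3-(allyloxy)-4-hydroxybenzoyl]-4-hydroxy-8,8-dimethyl-1,5,7-tris(3-methylbut-2-en-1-yl)bicyclo[3.3.1]non-3-ene-2,9-dione | CC(C)=CC[C@@H]1C[C@]2(CC=C(C)C)C(=O)[C@@](CC=C(C)C)(C(=O)C(C(=O)c3ccc(O)c(OCC=C)c3)=C2O)C1(C)C | intermediate (not isolated)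
25 | Aristophenone A, (1S,5S,7R)-3-(3,4-dihydroxybenzoyl)-4-hydroxy-8,8-dimethyl-1,5,7-tris(3-methylbut-2-en-1-yl)bicyclo[3.3.1]non-3-ene-2,9-dione (7-prenyl exo) | CC(C)=CC[C@@H]1C[C@]2(CC=C(C)C)C(=O)[C@@](CC=C(C)C)(C(=O)C(C(=O)c3ccc(O)c(O)c3)=C2O)C1(C)C | target

## Step count and risks

Total steps: 10. Longest linear sequence: 8 (steps 1, 2, 3, 5, 6, 7, 9, 10); steps 4 and 8 make reagents in parallel.

The three steps most likely to fail:

Step 5. O-alkylation of the phenoxide by the α-bromoketone, Favorskii chemistry of 13, or O-capture or C3-capture of the oxyallyl cation could all outrun the planned C5/C1 bond formation, and the enantioselectivity is untested. The fallback sets out from 10 and 13 and returns at 16. Compound 13 is condensed with aqueous hydroxylamine (NH2OH, ethanol, 0 °C) to 1,3-dibromo-3-methylbutan-2-one oxime F1. With Cs2CO3 and O-allyl-N-(9-anthracenylmethyl)cinchonidinium or -cinchoninium bromide (one pseudo-enantiomer, selected for the (1S,5S) bicycle) in CH2Cl2, F1 gives two nitrosoalkenes in turn, and both ring bonds are then made by soft conjugate additions of the ring carbons of 10 (first to the CH2 terminus, then to the Me2C terminus). This gives the bicyclic 7-hydroxyimino compound F2, which is cleaved with aqueous TiCl3 and NH4OAc in THF to the ketone 16.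

Step 7. The 7-endo hydroxyl sits in the concave pocket next to the quaternary C8 and may resist xanthate formation, or the enolate may be methylated. The fallback sets out from 16 and returns at 23, bypassing steps 6, 7 and 9 with an anionic rather than radical C7 prenylation. Wittig reaction of 16 with MeOCH=PPh3 gives the 7-(methoxymethylidene) enol ether F3. Mild hydrolysis (pyridinium tosylate, wet acetone) gives the epimerisable 7-exo-carbaldehyde F4. Its potassium enolate (KOC(CH3)3, THF, −78 °C) is alkylated by prenyl bromide 8 on the exo face to the 7-endo-formyl-7-exo-prenyl aldehyde F5. Stoichiometric RhCl(PPh3)3 in toluene at 110 °C then removes CO with retention, leaving H endo and the prenyl group exo, which is 23.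

Step 9. The tertiary allyl sulfone may add the hindered C7 radical too slowly, so that reduction, xanthate side reactions or cyclisation onto a bridgehead prenyl group win. The fallback sets out from 19 and returns at 25. Keck allylation with allyltributylstannane and azobisisobutyronitrile in benzene at 80 °C gives the 7-exo-allyl bis(allyl ether) F6. Deallylation with Pd(PPh3)4 and morpholine gives the 7-exo-allyl catechol F7. Cross-metathesis with 2-methylbut-2-ene (second-generation Grubbs catalyst, RuCl2(=CHPh)(PCy3)(H2IMes), CH2Cl2, 40 °C) turns the C7 allyl group into prenyl and gives 25.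

Further compounds
F1 | step 5 | 1,3-dibromo-3-methylbutan-2-one oxime | ON=C(CBr)C(C)(C)Br
F2 | step 5 | (1S,5S)-3-[3,4-bis(allyloxy)benzoyl]-4-hydroxy-7-(hydroxyimino)-8,8-dimethyl-1,5-bis(3-methylbut-2-en-1-yl)bicyclo[3.3.1]non-3-ene-2,9-dione | ON=C1C[C@]2(CC=C(C)C)C(=O)[C@@](CC=C(C)C)(C(=O)C(C(=O)c3ccc(OCC=C)c(OCC=C)c3)=C2O)C1(C)C
F3 | step 7 | (1S,5S)-3-[3,4-bis(allyloxy)benzoyl]-4-hydroxy-7-(methoxymethylidene)-8,8-dimethyl-1,5-bis(3-methylbut-2-en-1-yl)bicyclo[3.3.1]non-3-ene-2,9-dione | COC=C1C[C@]2(CC=C(C)C)C(=O)[C@@](CC=C(C)C)(C(=O)C(C(=O)c3ccc(OCC=C)c(OCC=C)c3)=C2O)C1(C)C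
F4 | step 7 | (1S,5S,7R)-3-[3,4-bis(allyloxy)benzoyl]-4-hydroxy-8,8-dimethyl-1,5-bis(3-methylbut-2-en-1-yl)-2,9-dioxobicyclo[3.3.1]non-3-ene-7-carbaldehyde (CHO exo) | O=C[C@@H]1C[C@]2(CC=C(C)C)C(=O)[C@@](CC=C(C)C)(C(=O)C(C(=O)c3ccc(OCC=C)c(OCC=C)c3)=C2O)C1(C)C
F5 | step 7 | 3-[3,4-bis(allyloxy)benzoyl]-4-hydroxy-8,8-dimethyl-1,5,7-tris(3-methylbut-2-en-1-yl)-2,9-dioxobicyclo[3.3.1]non-3-ene-7-carbaldehyde (7-prenyl exo, 7-CHO endo) | CC(C)=CC[C@]1(C=O)C[C@]2(CC=C(C)C)C(=O)[C@@](CC=C(C)C)(C(=O)C(C(=O)c3ccc(OCC=C)c(OCC=C)c3)=C2O)C1(C)C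
F6 | step 9 | 7-exo-allyl-3-[3,4-bis(allyloxy)benzoyl]-4-hydroxy-8,8-dimethyl-1,5-bis(3-methylbut-2-en-1-yl)bicyclo[3.3.1]non-3-ene-2,9-dione | C=CC[C@@H]1C[C@]2(CC=C(C)C)C(=O)[C@@](CC=C(C)C)(C(=O)C(C(=O)c3ccc(OCC=C)c(OCC=C)c3)=C2O)C1(C)C
F7 | step 9 | 7-exo-allyl-3-(3,4-dihydroxybenzoyl)-4-hydroxy-8,8-dimethyl-1,5-bis(3-methylbut-2-en-1-yl)bicyclo[3.3.1]non-3-ene-2,9-dione | C=CC[C@@H]1C[C@]2(CC=C(C)C)C(=O)[C@@](CC=C(C)C)(C(=O)C(C(=O)c3ccc(O)c(O)c3)=C2O)C1(C)C
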